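**Plan**

1. The target is (−)-epicatechin joined through C4 (β face) to C8 of (2R,3R)-taxifolin. The retrosynthesis first removes nine benzyl ethers and one ring-A bromine, then cuts C3–C4 of the lower ring C, then the lower O1–C2 ether bond, and last the bond from upper C4 to lower C8.
2. Enabling feature: the lower ring C is an α-ketol, with the C4 ketone on ring A next to the C3 carbinol. Opened at C3–C4, both carbons are aldehyde carbons, and the aromatic one can be made an acyl anion by a carbene.
3. Forward: the epicatechin flavan (upper rings A, C, B) is activated at C4 and joined to a salicylaldehyde (lower ring A). O-alkylation adds lower ring B with C2, a carbene-catalysed crossed benzoin closes lower ring C, and hydrogenolysis ends the route.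
4. Stereochemistry: upper C2 and C3 come from (−)-epicatechin, and upper C4 from attack anti to the 3-benzyloxy group. Lower C2 and C3 come from a chiral carbene acting on an epimerising aldehyde (dynamic kinetic resolution), with the trans ketol as the stable arrangement.

Key step: step 12

Assumption: one antipode of the triazolium salt is matched to the 2R,3R closure; it is assigned by a first trial and used in step 12.

**Step 1**
Reactants: 1 (−)-epicatechin
Product: 2 5,7,3',4'-tetra-O-benzyl-(−)-epicatechin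
Conditions: BnBr (4.4 equiv), K2CO3, DMF, 0 °C → rt
Reagents that add atoms: benzyl bromide, BrCc1ccccc1
Why: Williamson etherification with a weak base alkylates the four phenols only and leaves the C3 alcohol and both stereocentres untouched.

**Step 2**
Reactants: 2 5,7,3',4'-tetra-O-benzyl-(−)-epicatechin
Product: 3 3,5,7,3',4'-penta-O-benzyl-(−)-epicatechin
Conditions: NaH, BnBr, nBu4NI (cat.), DMF, 0 °C → rt
Reagents that add atoms: benzyl bromide, BrCc1ccccc1
Why: Williamson etherification of the C3 alkoxide; with all phenols capped, ring C cannot open through a quinone methide, so C2 and C3 keep their configuration.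

**Step 3**
Reactants: 3 3,5,7,3',4'-penta-O-benzyl-(−)-epicatechin
Product: 4 8-bromo-3,5,7,3',4'-penta-O-benzyl-epicatechin
Conditions: NBS (1.05 equiv), CH2Cl2, −40 °C → 0 °C, dark
Reagents that add atoms: N-bromosuccinimide, O=C1CCC(=O)N1Br
Why: Electrophilic aromatic bromination should go to C8, the most nucleophilic position of ring A; the bromine later keeps the C4 cation of one molecule from attacking ring A of another.

**Step 4**
Reactants: 4 8-bromo-3,5,7,3',4'-penta-O-benzyl-epicatechin
Product: 5 8-bromo-4β-(2-ethoxyethoxy)-3,5,7,3',4'-penta-O-benzyl-epicatechin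
Conditions: DDQ (2 equiv), 2-ethoxyethanol (5 equiv), CH2Cl2, rt
Reagents that add atoms: 2-ethoxyethanol, CCOCCO
Why: Benzylic oxidation by hydride abstraction with DDQ gives the C4 cation stabilised by ring A, which the alcohol traps anti to the 3-benzyloxy group; this centre is ionised again in step 6, so its configuration is of no consequence.

**Step 5**
Reactants: 6 2,4,6-trihydroxybenzaldehyde
Product: 7 2-hydroxy-4,6-bis(benzyloxy)benzaldehyde
Conditions: BnBr (2.1 equiv), K2CO3 (2.2 equiv), DMF, rt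
Reagents that add atoms: benzyl bromide, BrCc1ccccc1
Why: Williamson etherification should stop after two benzylations because the last ortho hydroxyl is held in a hydrogen bond to the formyl group.

**Step 6**
Reactants: 5 8-bromo-4β-(2-ethoxyethoxy)-3,5,7,3',4'-penta-O-benzyl-epicatechin; 7 2-hydroxy-4,6-bis(benzyloxy)benzaldehyde (3 equiv)
Product: 8 3-(8-bromo-3,5,7,3',4'-penta-O-benzyl-epicatechin-4β-yl)-2-hydroxy-4,6-bis(benzyloxy)benzaldehyde
Conditions: Me3SiOTf (0.2 equiv), CH2Cl2, −78 °C → −20 °C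
Reagents that add atoms: none
Why: Friedel–Crafts alkylation: the Lewis acid ionises the C4 ether of 5 and the cation is attacked by C3 of 7, ortho to the hydrogen-bonded phenol, from the face anti to the 3-benzyloxy group, which sets the 4β (3,4-trans) centre.

**Step 7**
Reactants: 9 3,4-dihydroxyphenylacetic acid
Product: 10 benzyl 2-[3,4-bis(benzyloxy)phenyl]acetate
Conditions: BnBr (3.3 equiv), K2CO3, DMF, 60 °C
Reagents that add atoms: benzyl bromide, BrCc1ccccc1
Why: Williamson etherification of both phenols and SN2 esterification of the carboxylate take place in one operation.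

**Step 8**
Reactants: 10 benzyl 2-[3,4-bis(benzyloxy)phenyl]acetate
Product: 12 benzyl 2-bromo-2-[3,4-bis(benzyloxy)phenyl]acetate (racemic), via lithium enolate 11 (not isolated)
Conditions: LiN(SiMe3)2 (1.05 equiv), THF, −78 °C; then NBS (1.1 equiv), −78 °C; aq. NH4Cl
Reagents that add atoms: N-bromosuccinimide, O=C1CCC(=O)N1Br; LiN(SiMe3)2, [Li]N([Si](C)(C)C)[Si](C)(C)C (lithium of 11 only)
Why: α-Halogenation of an ester enolate; the ionic pathway avoids the radical bromination that would attack the benzyl ether methylenes, and a racemic bromide suffices because this centre is equilibrated in step 12.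

**Step 9**
Reactants: 8 3-(8-bromo-penta-O-benzyl-epicatechin-4β-yl)-2-hydroxy-4,6-bis(benzyloxy)benzaldehyde; 12 benzyl 2-bromo-2-[3,4-bis(benzyloxy)phenyl]acetate (1.3 equiv)
Product: 13 benzyl 2-[3,4-bis(benzyloxy)phenyl]-2-[2-formyl-3,5-bis(benzyloxy)-6-(8-bromo-penta-O-benzyl-epicatechin-4β-yl)phenoxy]acetate (both epimers at the ether carbon)
Conditions: K2CO3, DMF, rt
Reagents that add atoms: none
Why: Williamson etherification (SN2) of the phenoxide with a reactive benzylic α-bromo ester forms the future O1–C2 bond; the epimer mixture is carried on.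

**Step 10**
Reactants: 13 aryl ether ester
Product: 14 2-[3,4-bis(benzyloxy)phenyl]-2-[2-(hydroxymethyl)-3,5-bis(benzyloxy)-6-(8-bromo-penta-O-benzyl-epicatechin-4β-yl)phenoxy]ethanol (both epimers)
Conditions: LiBH4 (3 equiv), THF, 0 °C → rt; aq. NH4Cl
Reagents that add atoms: none
Why: Hydride reduction with LiBH4 takes the aromatic aldehyde and the α-aryloxy-activated benzyl ester to the two primary alcohols and spares the aryl bromide and the benzyl ethers.

**Step 11**
Reactants: 14 diol
Product: 15 2-[3,4-bis(benzyloxy)phenyl]-2-[2-formyl-3,5-bis(benzyloxy)-6-(8-bromo-penta-O-benzyl-epicatechin-4β-yl)phenoxy]acetaldehyde (dialdehyde, both epimers at the future lower C2)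
Conditions: Dess–Martin periodinane (3 equiv), NaHCO3, CH2Cl2, 0 °C → rt; used at once
Reagents that add atoms: none
Why: Dess–Martin oxidation under bicarbonate buffer converts both primary alcohols to aldehydes without over-oxidation and without the acid that would ionise the electron-rich benzylic alcohol.

**Step 12**
Reactants: 15 dialdehyde (both C2 epimers)
Product: 16 8-bromo-3,5,7,3',4'-penta-O-benzyl-epicatechin-(4β→8)-5,7,3',4'-tetra-O-benzyl-(2R,3R)-taxifolin (lower ring 2,3-trans, lower 3-OH free)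
Conditions: cis-2-(pentafluorophenyl)-5a,10b-dihydro-4H,6H-indeno[2,1-b][1,2,4]triazolo[4,3-d][1,4]oxazin-2-ium tetrafluoroborate (20 mol%, the antipode that leads to the 2R,3R ketol), iPr2NEt (1 equiv), toluene (0.02 M), 4 Å sieves, argon, rt; AcOH quench
Reagents that add atoms: none
Why: Proposed new method: the triazolylidene freed by the amine adds to the aromatic formyl group of 15, proton transfer gives the hydroxy-enamine (Breslow intermediate), an acyl anion at the future C4, which attacks the tethered aliphatic formyl carbon (future C3) in a 6-exo-trig closure of lower ring C, and collapse of the adduct releases the carbene and leaves the C4 ketone beside the C3 hydroxyl. The closest known reaction type is the carbene-catalysed intramolecular crossed benzoin of 2-(2-oxoalkoxy)benzaldehydes to 3-hydroxychroman-4-ones, combined here with the known carbene-catalysed dynamic kinetic resolution of enolisable carbonyl acceptors; an aldehyde acceptor with a stereogenic, aryloxy-bearing α-carbon has not been closed in this way. C3 is set by the face of the aldehyde that the chiral hydroxy-enamine reaches in a chair-like transition state with the C2 aryl group equatorial, which gives the 2,3-trans ketol, also the more stable one. C2 is set by dynamic kinetic resolution: the α-aryl-α-aryloxy aldehyde should epimerise through its enol under the amine faster than it cyclises, and the catalyst, possibly helped by the upper unit, lets the 2R epimer close. The step needs the aromatic aldehyde to be the acyl donor and the aliphatic one the acceptor, without loss of the aryloxide from a carbene adduct of the latter; in its favour, the aliphatic formyl group sits on a branched, enolisable carbon that is hindered towards the bulky carbene and partly masked as enol, the aromatic aldehyde cannot enolise, both carbene additions are reversible, and the conjugated aryl ketone is the thermodynamic sink.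

**Step 13**
Reactants: 16 protected ketol
Product: 17 epicatechin-(4β→8)-(2R,3R)-taxifolin (target, CNP0210692.1)
Conditions: H2 (1 atm), Pd(OH)2/C, NaOAc (2 equiv), THF/MeOH, rt
Reagents that add atoms: none
Why: Hydrogenolysis cleaves the nine benzyl ethers and the aryl C–Br bond while acetate buffers the HBr; the chelated aryl ketone and the five stereocentres are expected to survive these near-neutral conditions.

**Compound list**

1 | (−)-epicatechin, (2R,3R)-2-(3,4-dihydroxyphenyl)chromane-3,5,7-triol | C1c2c(O)cc(O)cc2O[C@H](c2ccc(O)c(O)c2)[C@@H]1O | starting material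
2 | 5,7,3',4'-tetra-O-benzyl-(−)-epicatechin (2R,3R, 3-OH free) | C1c2c(OCc3ccccc3)cc(OCc3ccccc3)cc2O[C@H](c2ccc(OCc3ccccc3)c(OCc3ccccc3)c2)[C@@H]1O | intermediate
3 | 3,5,7,3',4'-penta-O-benzyl-(−)-epicatechin | C1c2c(OCc3ccccc3)cc(OCc3ccccc3)cc2O[C@H](c2ccc(OCc3ccccc3)c(OCc3ccccc3)c2)[C@@H]1OCc3ccccc3 | intermediate
4 | 8-bromo-3,5,7,3',4'-penta-O-benzyl-epicatechin (2,3-cis as in 1) | C1c2c(OCc3ccccc3)cc(OCc3ccccc3)c(Br)c2O[C@H](c2ccc(OCc3ccccc3)c(OCc3ccccc3)c2)[C@@H]1OCc3ccccc3 | intermediate
5 | 8-bromo-4β-(2-ethoxyethoxy)-3,5,7,3',4'-penta-O-benzyl-epicatechin (2,3-cis, 3,4-trans) | CCOCCO[C@H]1c2c(OCc3ccccc3)cc(OCc3ccccc3)c(Br)c2O[C@H](c2ccc(OCc3ccccc3)c(OCc3ccccc3)c2)[C@@H]1OCc3ccccc3 | intermediate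
6 | 2,4,6-trihydroxybenzaldehyde | O=Cc1c(O)cc(O)cc1O | starting material
7 | 2-hydroxy-4,6-bis(benzyloxy)benzaldehyde | O=Cc1c(O)cc(OCc2ccccc2)cc1OCc2ccccc2 | intermediate
8 | 3-(8-bromo-3,5,7,3',4'-penta-O-benzyl-epicatechin-4β-yl)-2-hydroxy-4,6-bis(benzyloxy)benzaldehyde (upper ring 2,3-cis, 3,4-trans) | O=Cc1c(OCc2ccccc2)cc(OCc2ccccc2)c([C@H]3c4c(OCc2ccccc2)cc(OCc2ccccc2)c(Br)c4O[C@H](c4ccc(OCc2ccccc2)c(OCc2ccccc2)c4)[C@@H]3OCc2ccccc2)c1O | intermediate
9 | 3,4-dihydroxyphenylacetic acid | OC(=O)Cc1ccc(O)c(O)c1 | starting material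
10 | benzyl 2-[3,4-bis(benzyloxy)phenyl]acetate | O=C(OCc1ccccc1)Cc1ccc(OCc2ccccc2)c(OCc2ccccc2)c1 | intermediate
11 | lithium enolate of 10 | [Li]OC(OCc1ccccc1)=Cc1ccc(OCc2ccccc2)c(OCc2ccccc2)c1 | intermediate
12 | benzyl 2-bromo-2-[3,4-bis(benzyloxy)phenyl]acetate (racemic) | O=C(OCc1ccccc1)C(Br)c1ccc(OCc2ccccc2)c(OCc2ccccc2)c1 | intermediate
13 | benzyl 2-[3,4-bis(benzyloxy)phenyl]-2-[2-formyl-3,5-bis(benzyloxy)-6-(8-bromo-penta-O-benzyl-epicatechin-4β-yl)phenoxy]acetate (both epimers at the ether carbon) | O=Cc1c(OCc2ccccc2)cc(OCc2ccccc2)c([C@H]3c4c(OCc2ccccc2)cc(OCc2ccccc2)c(Br)c4O[C@H](c4ccc(OCc2ccccc2)c(OCc2ccccc2)c4)[C@@H]3OCc2ccccc2)c1OC(C(=O)OCc2ccccc2)c5ccc(OCc2ccccc2)c(OCc2ccccc2)c5 | intermediate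
14 | 2-[3,4-bis(benzyloxy)phenyl]-2-[2-(hydroxymethyl)-3,5-bis(benzyloxy)-6-(8-bromo-penta-O-benzyl-epicatechin-4β-yl)phenoxy]ethanol (both epimers) | OCc1c(OCc2ccccc2)cc(OCc2ccccc2)c([C@H]3c4c(OCc2ccccc2)cc(OCc2ccccc2)c(Br)c4O[C@H](c4ccc(OCc2ccccc2)c(OCc2ccccc2)c4)[C@@H]3OCc2ccccc2)c1OC(CO)c5ccc(OCc2ccccc2)c(OCc2ccccc2)c5 | intermediate
15 | 2-[3,4-bis(benzyloxy)phenyl]-2-[2-formyl-3,5-bis(benzyloxy)-6-(8-bromo-penta-O-benzyl-epicatechin-4β-yl)phenoxy]acetaldehyde (dialdehyde, both epimers) | O=Cc1c(OCc2ccccc2)cc(OCc2ccccc2)c([C@H]3c4c(OCc2ccccc2)cc(OCc2ccccc2)c(Br)c4O[C@H](c4ccc(OCc2ccccc2)c(OCc2ccccc2)c4)[C@@H]3OCc2ccccc2)c1OC(C=O)c5ccc(OCc2ccccc2)c(OCc2ccccc2)c5 | intermediate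
16 | 8-bromo-3,5,7,3',4'-penta-O-benzyl-epicatechin-(4β→8)-5,7,3',4'-tetra-O-benzyl-(2R,3R)-taxifolin (lower 3-OH free, 2,3-trans) | O=C1c2c(OCc5ccccc5)cc(OCc5ccccc5)c([C@H]3c4c(OCc5ccccc5)cc(OCc5ccccc5)c(Br)c4O[C@H](c4ccc(OCc5ccccc5)c(OCc5ccccc5)c4)[C@@H]3OCc5ccccc5)c2O[C@H](c2ccc(OCc5ccccc5)c(OCc5ccccc5)c2)[C@H]1O | intermediate
17 | epicatechin-(4β→8)-(2R,3R)-taxifolin, (2R,3R)-2-(3,4-dihydroxyphenyl)-8-[(2R,3R,4R)-2-(3,4-dihydroxyphenyl)-3,5,7-trihydroxychroman-4-yl]-3,5,7-trihydroxychroman-4-one | O=C1c2c(O)cc(O)c([C@H]3c4c(O)cc(O)cc4O[C@H](c4ccc(O)c(O)c4)[C@@H]3O)c2O[C@H](c2ccc(O)c(O)c2)[C@H]1O | target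

**Count**

Total steps: 13. Longest linear sequence: 10 steps (1, 2, 3, 4, 6, 9, 10, 11, 12, 13).

**Steps most likely to fail**

Step 12 (carries the label). The carbene may add to the aliphatic formyl group instead of the aromatic one. The hydroxy-enamine formed there can expel the aryloxide (internal redox to an aryl ester) or act as the donor and reverse the roles of the two aldehydes. Discrimination between the two C2 epimers may also be weak.

The fallback builds lower ring C by the established chalcone epoxide route; it sets out from 5 and returns at 16. Compound 5 is coupled, as in step 6, with commercial 1-[2-hydroxy-4,6-bis(benzyloxy)phenyl]ethanone F1 to give 1-[3-(8-bromo-penta-O-benzyl-epicatechin-4β-yl)-2-hydroxy-4,6-bis(benzyloxy)phenyl]ethanone F2. The shielded phenol is capped (NaH, MeOCH2Cl, DMF) as the methoxymethyl ether F3. Claisen–Schmidt condensation with commercial 3,4-bis(benzyloxy)benzaldehyde F4 (KOH, EtOH/THF) gives the E-chalcone F5. Juliá–Colonna epoxidation (poly-L-leucine, urea–hydrogen peroxide, DBU, THF) should give the (αR,βS)-epoxy ketone F6. HCl in MeOH/THF then removes the acetal, and the freed phenol opens the epoxide at the benzylic carbon with inversion, giving the 2,3-trans (2R,3R) ketol 16.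

Step 6. C-alkylation of the formyl-deactivated ring may be slow. Attack may also go para to the phenol (between the two benzyloxy groups) instead of ortho, or O-alkylation may fail to rearrange to carbon.

The fallback removes the regiochemical question with a symmetric nucleophile; it sets out from 6 and 5 and returns at 8. Compound 6 is benzylated once at its unchelated para hydroxyl (BnBr 1 equiv, NaHCO3, DMF) to 4-(benzyloxy)-2,6-dihydroxybenzaldehyde F7, whose two free ring positions are equivalent and more nucleophilic. Friedel–Crafts coupling with 5 (Me3SiOTf, CH2Cl2/THF, −40 °C) gives 3-(8-bromo-penta-O-benzyl-epicatechin-4β-yl)-4-(benzyloxy)-2,6-dihydroxybenzaldehyde F8 as the only possible C-regioisomer. BnBr (1 equiv) with K2CO3 then benzylates the hydroxyl remote from the flavanyl group, the less shielded of the two, to give 8.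

Step 9. SN2 at the shielded, hydrogen-bonded phenoxide may be sluggish. Under base, the acidic α-hydrogen of the product can also lead to aldol closure onto the neighbouring formyl group, and the bromide can be lost by elimination or solvolysis.

The fallback forms the same ether under neutral conditions by carbene O–H insertion; it sets out from 10 and 8 and returns at 13. Diazo transfer to 10 (4-acetamidobenzenesulfonyl azide, DBU, MeCN) gives benzyl 2-diazo-2-[3,4-bis(benzyloxy)phenyl]acetate F9. Rh2(OAc)4 (1 mol%) in CH2Cl2 at rt then inserts the derived carbene into the O–H bond of 8 to give 13.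

**Further compounds**

F1 | step 12 | 1-[2-hydroxy-4,6-bis(benzyloxy)phenyl]ethanone | CC(=O)c1c(O)cc(OCc2ccccc2)cc1OCc2ccccc2
F2 | step 12 | 1-[3-(8-bromo-penta-O-benzyl-epicatechin-4β-yl)-2-hydroxy-4,6-bis(benzyloxy)phenyl]ethanone | CC(=O)c1c(OCc2ccccc2)cc(OCc2ccccc2)c([C@H]3c4c(OCc2ccccc2)cc(OCc2ccccc2)c(Br)c4O[C@H](c4ccc(OCc2ccccc2)c(OCc2ccccc2)c4)[C@@H]3OCc2ccccc2)c1O
F3 | step 12 | methoxymethyl ether of F2 | CC(=O)c1c(OCc2ccccc2)cc(OCc2ccccc2)c([C@H]3c4c(OCc2ccccc2)cc(OCc2ccccc2)c(Br)c4O[C@H](c4ccc(OCc2ccccc2)c(OCc2ccccc2)c4)[C@@H]3OCc2ccccc2)c1OCOC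
F4 | step 12 | 3,4-bis(benzyloxy)benzaldehyde | O=Cc1ccc(OCc2ccccc2)c(OCc2ccccc2)c1
F5 | step 12 | (E)-chalcone from F3 and F4 | O=C(/C=C/c5ccc(OCc2ccccc2)c(OCc2ccccc2)c5)c1c(OCc2ccccc2)cc(OCc2ccccc2)c([C@H]3c4c(OCc2ccccc2)cc(OCc2ccccc2)c(Br)c4O[C@H](c4ccc(OCc2ccccc2)c(OCc2ccccc2)c4)[C@@H]3OCc2ccccc2)c1OCOC
F6 | step 12 | (αR,βS)-trans-epoxy ketone of F5 | O=C([C@@H]6O[C@H]6c5ccc(OCc2ccccc2)c(OCc2ccccc2)c5)c1c(OCc2ccccc2)cc(OCc2ccccc2)c([C@H]3c4c(OCc2ccccc2)cc(OCc2ccccc2)c(Br)c4O[C@H](c4ccc(OCc2ccccc2)c(OCc2ccccc2)c4)[C@@H]3OCc2ccccc2)c1OCOC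
F7 | step 6 | 4-(benzyloxy)-2,6-dihydroxybenzaldehyde | O=Cc1c(O)cc(OCc2ccccc2)cc1O
F8 | step 6 | 3-(8-bromo-penta-O-benzyl-epicatechin-4β-yl)-4-(benzyloxy)-2,6-dihydroxybenzaldehyde | O=Cc1c(O)cc(OCc2ccccc2)c([C@H]3c4c(OCc2ccccc2)cc(OCc2ccccc2)c(Br)c4O[C@H](c4ccc(OCc2ccccc2)c(OCc2ccccc2)c4)[C@@H]3OCc2ccccc2)c1O
F9 | step 9 | benzyl 2-diazo-2-[3,4-bis(benzyloxy)phenyl]acetate | O=C(OCc1ccccc1)C(=[N+]=[N-])c1ccc(OCc2ccccc2)c(OCc2ccccc2)c1
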